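**Retrosynthetic overview**
1. The target is the desilylated form of a bis-silyl chromene. Its 2H-pyran ring (O-1, C-2, C-3, C-4, C-4a, C-8a) is not closed directly: it comes from one-carbon ring expansion of a 2,2-dimethyl-2,3-dihydrobenzofuran ring (O-1, C-2, C-3, C-3a, C-7a) carrying CH2OMs on C-3.
2. Key step, one flask: a sensitized stilbene/prenyl [2+2] closes the cyclopentane and then the cyclobutane; addition of HFIP then triggers the 1,2-aryl shift and elimination that turn the furan ring into the pyran ring.
3. Enabling feature: the migrating arene carbon (C-3a, later C-4a) is para to the methoxy-bearing carbon and ortho to the ring oxygen, so it bridges readily (phenonium). The stereogenic C-3 of the five-membered ring is peri to the styryl carbon, steers the cycloaddition face, and is then erased as it becomes an sp2 carbon of the chromene.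
4. The cycloaddition precursor comes from Horner–Wadsworth–Emmons olefination of a lactol with a catechol benzylphosphonate; the lactol comes from a lactone made by cobalt-catalysed asymmetric hydroboration of a 3-methylidene-dihydrobenzofuran.
5. That alkene comes from a 5-exo-dig reductive Heck cyclization of an aryl 1,1-dimethylpropargyl ether plus a Stille prenylation, starting from methyl 3-hydroxy-5-methoxybenzoate. Ring order: dihydrofuran, temporary lactone, cyclopentane, cyclobutane, pyran by expansion.

Key step: step 13

Remark 1: in step 13 the cyclobutane is assumed to form on the styrene face opposite to the C-3 CH2OMs arm; if the opposite sense prevailed, only the ligand antipode in step 6 would be exchanged.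
Remark 2: benzofuran and chromene numbering is used in names; TBS = tert-butyldimethylsilyl; aldehyde 11 is taken as a catalogue compound.

Step 1
Reactants: 1 methyl 3-hydroxy-5-methoxybenzoate
Product: 2 methyl 2-bromo-5-hydroxy-3-methoxybenzoate
Conditions: NBS (1.0 equiv), MeCN, −10 to 0 °C
Reagents that add atoms: N-bromosuccinimide, O=C1CCC(=O)N1Br
Why: Electrophilic aromatic bromination in which the free hydroxyl, the strongest donor, directs para to the carbon that is also ortho to OMe, while the site between the two oxygens is the most hindered and reacts last.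

Step 2
Reactants: 2 methyl 2-bromo-5-hydroxy-3-methoxybenzoate
Product: 3 methyl 2-bromo-5-hydroxy-6-iodo-3-methoxybenzoate
Conditions: NIS (1.05 equiv), TFA (10 mol%), MeCN, 0 °C
Reagents that add atoms: N-iodosuccinimide, O=C1CCC(=O)N1I
Why: Acid-activated electrophilic iodination should take the remaining position that is ortho to the hydroxyl and para to the methoxy group (the carbon between the two oxygens lacks para activation), giving C–I and C–Br bonds that two later palladium steps can address one after the other.

Step 3
Reactants: 3 methyl 2-bromo-5-hydroxy-6-iodo-3-methoxybenzoate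
Product: 4 methyl 2-bromo-6-iodo-3-methoxy-5-[(2-methylbut-3-yn-2-yl)oxy]benzoate
Conditions: 3-chloro-3-methylbut-1-yne (1.5 equiv), DBU (1.7 equiv), CuCl2·2H2O (1 mol%), MeCN, 0 °C
Reagents that add atoms: 3-chloro-3-methylbut-1-yne, CC(C)(Cl)C#C
Why: Copper-catalysed O-propargylation of the phenol with the tertiary propargylic chloride gives the tertiary aryl propargyl ether far below the temperature of its Claisen rearrangement.

Step 4
Reactants: 4 methyl 2-bromo-6-iodo-3-methoxy-5-[(2-methylbut-3-yn-2-yl)oxy]benzoate
Product: 5 methyl 5-bromo-6-methoxy-2,2-dimethyl-3-methylidene-2,3-dihydro-1-benzofuran-4-carboxylate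
Conditions: Pd(OAc)2 (5 mol%), PPh3 (10 mol%), HCO2Na (1.5 equiv), DMF, 60 °C
Reagents that add atoms: none
Why: Reductive Heck cyclization in which zerovalent palladium inserts into C–I in preference to C–Br, 5-exo-dig syn-carbopalladation of the alkyne closes the dihydrofuran, and formate delivers hydride to the vinylpalladium, the quaternary C-2 preventing aromatization to a benzofuran.

Step 5
Reactants: 5 methyl 5-bromo-6-methoxy-2,2-dimethyl-3-methylidene-2,3-dihydro-1-benzofuran-4-carboxylate
Product: 6 methyl 6-methoxy-2,2-dimethyl-3-methylidene-5-(3-methylbut-2-en-1-yl)-2,3-dihydro-1-benzofuran-4-carboxylate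
Conditions: tributyl(3-methylbut-2-en-1-yl)stannane (1.3 equiv), Pd2(dba)3 (2.5 mol%), P(t-Bu)3 (10 mol%), CsF (2.2 equiv), 1,4-dioxane, 90 °C
Reagents that add atoms: tributyl(3-methylbut-2-en-1-yl)stannane, CCCC[Sn](CCCC)(CCCC)CC=C(C)C
Why: Stille coupling at the remaining C–Br bond, with a bulky electron-rich phosphine to overcome the two ortho substituents, should transfer the prenyl group through its unsubstituted carbon.

Step 6
Reactants: 6 methyl 6-methoxy-2,2-dimethyl-3-methylidene-5-(3-methylbut-2-en-1-yl)-2,3-dihydro-1-benzofuran-4-carboxylate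
Product: 9 (S)-lactone (peri-fused isochroman-1-one), via pinacol boronate 7 (not isolated), via hydroxy ester 8 (not isolated)
Conditions: (IPO)CoCl2 (2 mol%; IPO = chiral iminopyridine-oxazoline ligand, antipode chosen for the (S) centre), NaBHEt3 (4 mol%), HBpin (1.3 equiv), THF, 25 °C; then H2O2 (30% aq.), NaOH (2 M), 0 °C; then TsOH·H2O (5 mol%), toluene, 50 °C
Reagents that add atoms: pinacolborane (boron of 7), CC1(C)OBOC1(C)C; hydrogen peroxide (oxygen of 8 and 9), OO
Why: Cobalt-hydride-catalysed anti-Markovnikov asymmetric hydroboration of the 1,1-disubstituted aryl alkene (the trisubstituted prenyl alkene is inert), in which the chiral ligand selects the alkene face and so sets C-3, followed by stereoretentive oxidation and acid-catalysed lactonization with the peri ester.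

Step 7
Reactants: 9 (S)-lactone
Product: 10 lactol (cyclic hemiacetal of 9, anomer mixture)
Conditions: DIBAL-H (1.1 equiv), CH2Cl2, −78 °C; aqueous Rochelle salt
Reagents that add atoms: none
Why: Partial reduction of the lactone stops at the lactol because the tetrahedral aluminium hemiacetal is stable at −78 °C, and C-3 is not touched.

Step 8
Reactants: 11 3,4-bis[(tert-butyldimethylsilyl)oxy]benzaldehyde
Product: 12 {3,4-bis[(tert-butyldimethylsilyl)oxy]phenyl}methanol
Conditions: NaBH4 (1.0 equiv), MeOH, 0 °C
Reagents that add atoms: none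
Why: Chemoselective borohydride reduction of the aldehyde under conditions that leave the aryl silyl ethers intact.

Step 9
Reactants: 12 {3,4-bis[(tert-butyldimethylsilyl)oxy]phenyl}methanol
Product: 13 4-(bromomethyl)-1,2-bis[(tert-butyldimethylsilyl)oxy]benzene
Conditions: CBr4 (1.2 equiv), PPh3 (1.25 equiv), CH2Cl2, 0 °C
Reagents that add atoms: carbon tetrabromide, BrC(Br)(Br)Br
Why: Appel bromination converts the benzylic alcohol to the bromide under neutral conditions that spare the silyl ethers.

Step 10
Reactants: 13 4-(bromomethyl)-1,2-bis[(tert-butyldimethylsilyl)oxy]benzene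
Product: 14 diethyl ({3,4-bis[(tert-butyldimethylsilyl)oxy]phenyl}methyl)phosphonate
Conditions: P(OEt)3 (3 equiv, neat), 120 °C
Reagents that add atoms: triethyl phosphite, CCOP(OCC)OCC
Why: Michaelis–Arbuzov reaction of the reactive benzylic bromide with triethyl phosphite.

Step 11
Reactants: 10 lactol; 14 diethyl ({3,4-bis[(tert-butyldimethylsilyl)oxy]phenyl}methyl)phosphonate
Product: 15 [(3S)-4-{(E)-2-[3,4-bis(TBSO)phenyl]ethenyl}-6-methoxy-2,2-dimethyl-5-(3-methylbut-2-en-1-yl)-2,3-dihydro-1-benzofuran-3-yl]methanol
Conditions: 14 (1.5 equiv), NaHMDS (3.0 equiv), THF, 0 to 45 °C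
Reagents that add atoms: none
Why: Horner–Wadsworth–Emmons olefination on the open hydroxy-aldehyde form of the lactol should give the (E)-stilbene and release the lactol oxygen as the primary alcohol, while C-3, not alpha to the carbonyl, keeps its configuration.

Step 12
Reactants: 15 stilbene alcohol
Product: 16 [(3S)-4-{(E)-2-[3,4-bis(TBSO)phenyl]ethenyl}-6-methoxy-2,2-dimethyl-5-(3-methylbut-2-en-1-yl)-2,3-dihydro-1-benzofuran-3-yl]methyl methanesulfonate
Conditions: MsCl (1.2 equiv), Et3N (1.5 equiv), CH2Cl2, −20 °C
Reagents that add atoms: methanesulfonyl chloride, CS(=O)(=O)Cl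
Why: Sulfonylation of the primary alcohol via sulfene at low temperature in a non-ionizing solvent, where the beta-aryl mesylate should not yet ionize.

Step 13
Reactants: 16 stilbene mesylate
Product: 18 bis-TBS ether of the target (2H-chromene), via cycloadduct mesylate 17 (not isolated)
Conditions: [Ir(dF(CF3)ppy)2(dtbbpy)]PF6 (1 mol%), 2,6-di-tert-butyl-4-methylpyridine (1.5 equiv), MeCN (0.01 M, degassed), blue LEDs (450 nm), 20 °C; then HFIP (equal volume), 55 °C, dark
Reagents that add atoms: none
Why: Triplet energy transfer from the excited iridium sensitizer to the styrene (visible-light-sensitized intramolecular styrene–alkene [2+2]; alkene geometry is lost in the triplet) lets the benzylic carbon attack the prenyl CH in a 5-exo-trig closure of the cyclopentane, and the benzylic/tertiary 1,4-diradical then recombines after intersystem crossing to close the cyclobutane. The cis ring fusion is imposed by the bicyclo[3.2.0] geometry and the aryl group settles cis to the neighbouring ring-fusion hydrogen on the convex face because the diradical relaxes before closure; the absolute sense comes from the (S) centre at C-3 of the dihydrobenzofuran, whose pseudo-axial CH2OMs arm is peri to the styryl group and pushes its distal carbon, and hence the cyclobutane, to the opposite face (1,4-induction through allylic strain), giving 17. HFIP then ionizes the primary mesylate with participation of arene carbon C-3a, which is para to the methoxy group and ortho to the ring oxygen (phenonium ion); the five-membered ring opens to the six-membered chromanyl cation, which loses a proton (directly or after a 1,2-hydride shift to the benzylic position) to give the 3,4-double bond of the chromene, a Wagner–Meerwein ring expansion of the neophyl type as known for benzo-fused cycloalkylmethyl sulfonates, and the auxiliary stereocentre is erased. The step needs the cycloaddition to finish before ionization, which the non-ionizing first solvent secures, and aryl migration to win over hydride shift, which the doubly oxygen-activated migrating carbon secures, while the hindered pyridine removes the acid so that chromene and silyl ethers survive. Carrying the photolabile chromene as the saturated five-membered ring through the irradiation also keeps it out of the excited-state chemistry.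

Step 14
Reactants: 18 bis-TBS ether of the target
Product: 19 target CNP0207533.1
Conditions: TBAF (2.4 equiv), AcOH (2.4 equiv), THF, 0 °C, argon
Reagents that add atoms: none
Why: Fluoride-mediated cleavage of both aryl silyl ethers, buffered with acetic acid so that the catechol, the chromene and the cyclobutane are not exposed to base, affects no stereocentre.

**Compound list**
1 | methyl 3-hydroxy-5-methoxybenzoate | COC(=O)c1cc(O)cc(OC)c1 | starting material
2 | methyl 2-bromo-5-hydroxy-3-methoxybenzoate | COC(=O)c1cc(O)cc(OC)c1Br | intermediate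
3 | methyl 2-bromo-5-hydroxy-6-iodo-3-methoxybenzoate | COC(=O)c1c(I)c(O)cc(OC)c1Br | intermediate
4 | methyl 2-bromo-6-iodo-3-methoxy-5-[(2-methylbut-3-yn-2-yl)oxy]benzoate | COC(=O)c1c(I)c(OC(C)(C)C#C)cc(OC)c1Br | intermediate
5 | methyl 5-bromo-6-methoxy-2,2-dimethyl-3-methylidene-2,3-dihydro-1-benzofuran-4-carboxylate | COC(=O)c1c(Br)c(OC)cc2OC(C)(C)C(=C)c12 | intermediate
6 | methyl 6-methoxy-2,2-dimethyl-3-methylidene-5-(3-methylbut-2-en-1-yl)-2,3-dihydro-1-benzofuran-4-carboxylate | COC(=O)c1c(CC=C(C)C)c(OC)cc2OC(C)(C)C(=C)c12 | intermediate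
7 | methyl (3R)-6-methoxy-2,2-dimethyl-5-(3-methylbut-2-en-1-yl)-3-[(4,4,5,5-tetramethyl-1,3,2-dioxaborolan-2-yl)methyl]-2,3-dihydro-1-benzofuran-4-carboxylate (same spatial arrangement as (3S)-8; the descriptor changes because CH2B ranks below the aryl carbon) | COC(=O)c1c(CC=C(C)C)c(OC)cc2OC(C)(C)[C@H](CB3OC(C)(C)C(C)(C)O3)c12 | intermediate (not isolated)
8 | methyl (3S)-3-(hydroxymethyl)-6-methoxy-2,2-dimethyl-5-(3-methylbut-2-en-1-yl)-2,3-dihydro-1-benzofuran-4-carboxylate | COC(=O)c1c(CC=C(C)C)c(OC)cc2OC(C)(C)[C@H](CO)c12 | intermediate (not isolated)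
9 | (S)-lactone: delta-lactone closed between the C-4 carboxyl and the C-3 CH2O group of 8 (dihydrobenzofuran peri-fused to an isochroman-1-one) | O=C1OC[C@H]2C(C)(C)Oc3cc(OC)c(CC=C(C)C)c1c32 | intermediate
10 | lactol: cyclic hemiacetal obtained from 9, (S) at the former C-3, anomer mixture | OC1OC[C@H]2C(C)(C)Oc3cc(OC)c(CC=C(C)C)c1c32 | intermediate
11 | 3,4-bis[(tert-butyldimethylsilyl)oxy]benzaldehyde | O=Cc1ccc(O[Si](C)(C)C(C)(C)C)c(O[Si](C)(C)C(C)(C)C)c1 | starting material
12 | {3,4-bis[(tert-butyldimethylsilyl)oxy]phenyl}methanol | OCc1ccc(O[Si](C)(C)C(C)(C)C)c(O[Si](C)(C)C(C)(C)C)c1 | intermediate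
13 | 4-(bromomethyl)-1,2-bis[(tert-butyldimethylsilyl)oxy]benzene | BrCc1ccc(O[Si](C)(C)C(C)(C)C)c(O[Si](C)(C)C(C)(C)C)c1 | intermediate
14 | diethyl ({3,4-bis[(tert-butyldimethylsilyl)oxy]phenyl}methyl)phosphonate | CCOP(=O)(OCC)Cc1ccc(O[Si](C)(C)C(C)(C)C)c(O[Si](C)(C)C(C)(C)C)c1 | intermediate
15 | [(3S)-4-{(E)-2-[3,4-bis(TBSO)phenyl]ethenyl}-6-methoxy-2,2-dimethyl-5-(3-methylbut-2-en-1-yl)-2,3-dihydro-1-benzofuran-3-yl]methanol | OC[C@H]1C(C)(C)Oc2cc(OC)c(CC=C(C)C)c(/C=C/c3ccc(O[Si](C)(C)C(C)(C)C)c(O[Si](C)(C)C(C)(C)C)c3)c21 | intermediate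
16 | methanesulfonate of 15, (3S) | CS(=O)(=O)OC[C@H]1C(C)(C)Oc2cc(OC)c(CC=C(C)C)c(/C=C/c3ccc(O[Si](C)(C)C(C)(C)C)c(O[Si](C)(C)C(C)(C)C)c3)c21 | intermediate
17 | cycloadduct mesylate: (3S)-2,2-dimethyl-2,3-dihydrobenzofuran-3-ylmethyl methanesulfonate whose benzene ring (C-4/C-5) is fused to the cyclopentane of a cis-bicyclo[3.2.0] unit; cyclobutane with a gem-dimethyl carbon, (S) at the ring-fusion carbon next to the benzylic CH2, (R) at the benzylic ring-fusion carbon, (S) at the carbon bearing the 3,4-bis(TBSO)phenyl group; CH2OMs anti to the cyclobutane | COc1cc2OC(C)(C)[C@H](COS(C)(=O)=O)c2c2c1C[C@H]1[C@@H]2[C@H](c2ccc(O[Si](C)(C)C(C)(C)C)c(O[Si](C)(C)C(C)(C)C)c2)C1(C)C | intermediate (not isolated)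
18 | bis-TBS ether of the target: 7-methoxy-2,2-dimethyl-2H-chromene fused across C-5/C-6 to the same cis-bicyclo[3.2.0] unit (S, R, S as in 17) | COc1cc2c(c3c1C[C@H]1[C@@H]3[C@H](c3ccc(O[Si](C)(C)C(C)(C)C)c(O[Si](C)(C)C(C)(C)C)c3)C1(C)C)C=CC(C)(C)O2 | intermediate
19 | target CNP0207533.1: 4-substituted benzene-1,2-diol on the (S) cyclobutane carbon of the 7-methoxy-2,2-dimethyl-2H-chromene-fused cis-cyclobuta-indane; (S) at the ring-fusion carbon next to CH2, (R) at the benzylic ring-fusion carbon | COc1cc2c(c3c1C[C@H]1[C@@H]3[C@H](c3ccc(O)c(O)c3)C1(C)C)C=CC(C)(C)O2 | target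

Total step count: 14. Longest linear sequence: 11 steps (steps 1–7 and 11–14).

**Steps most likely to fail**

Step 13. The C-3 arm may discriminate the two faces of the twisted styrene too weakly in the excited state. The mesylate may also ionize before the cycloaddition is complete, which removes the controlling centre, or hydride and methyl shifts may compete with aryl migration. The fallback sets out from 15 and comes back at 17. The alcohol is capped with pivaloyl chloride and pyridine as the pivalate of 15 F1, a bulkier arm that cannot ionize. F1 is cyclized in the ground state by hole catalysis (radical-cation [2+2] with tris(4-bromophenyl)aminium hexachloroantimonate, (4-BrC6H4)3N·SbCl6, CH2Cl2, 0 °C) to the cycloadduct pivalate F2. The unwanted facial isomer is a diastereomer as long as C-3 is stereogenic, so it is removed by chromatography at this stage. DIBAL-H at −78 °C then frees the cycloadduct alcohol F3, which is mesylated (MsCl, Et3N) to 17, now isolated, and ring-expanded in buffered HFIP as in the second half of step 13.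

Step 6. Hydrometalation of the alkene, flanked by the quaternary C-2 and the peri ester, may be slow and poorly face-selective, so that 9 forms in low enantiomeric purity. The fallback sets out from scalemic 9 and comes back at 9, replacing catalyst control by classical resolution. AlMe3-mediated aminolysis with (S)-1-phenylethanamine opens the lactone to the (3S) hydroxy amide F4 and, from the minor enantiomer, the (3R) hydroxy amide F5. The diastereomers are separated by crystallization or chromatography, and F4 is relactonized (TsOH, toluene, 80 °C) to enantiopure 9.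

Step 11. The ring–chain equilibrium of the lactol may lie on the closed side, and the aldehyde, once open, is shielded by two ortho substituents, so the phosphonate anion may add slowly and decompose. The fallback sets out from 10 and comes back at 15. The lactol is methylenated with the small ylide Ph3P=CH2 (Wittig; from methyltriphenylphosphonium bromide and KOt-Bu, THF) to the styrene alcohol F6. The aryl group is then introduced by a Mizoroki–Heck reaction with 4-bromo-1,2-bis[(tert-butyldimethylsilyl)oxy]benzene F7, made from 4-bromocatechol with TBSCl and imidazole. Under Pd2(dba)3, P(t-Bu)3 and Cy2NMe in dioxane at 80 °C, syn insertion and syn beta-hydride elimination should give the (E)-stilbene 15.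

Further compounds
F1 | step 13 | pivalate of 15, (3S) | CC(C)(C)C(=O)OC[C@H]1C(C)(C)Oc2cc(OC)c(CC=C(C)C)c(/C=C/c3ccc(O[Si](C)(C)C(C)(C)C)c(O[Si](C)(C)C(C)(C)C)c3)c21
F2 | step 13 | cycloadduct pivalate (as 17 with OPiv in place of OMs) | COc1cc2OC(C)(C)[C@H](COC(=O)C(C)(C)C)c2c2c1C[C@H]1[C@@H]2[C@H](c2ccc(O[Si](C)(C)C(C)(C)C)c(O[Si](C)(C)C(C)(C)C)c2)C1(C)C
F3 | step 13 | cycloadduct alcohol (as 17 with OH in place of OMs) | COc1cc2OC(C)(C)[C@H](CO)c2c2c1C[C@H]1[C@@H]2[C@H](c2ccc(O[Si](C)(C)C(C)(C)C)c(O[Si](C)(C)C(C)(C)C)c2)C1(C)C
F4 | step 6 | (3S)-3-(hydroxymethyl)-6-methoxy-2,2-dimethyl-5-(3-methylbut-2-en-1-yl)-N-[(1S)-1-phenylethyl]-2,3-dihydro-1-benzofuran-4-carboxamide | C[C@H](NC(=O)c1c(CC=C(C)C)c(OC)cc2OC(C)(C)[C@H](CO)c12)c1ccccc1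
F5 | step 6 | (3R)-3-(hydroxymethyl)-6-methoxy-2,2-dimethyl-5-(3-methylbut-2-en-1-yl)-N-[(1S)-1-phenylethyl]-2,3-dihydro-1-benzofuran-4-carboxamide | C[C@H](NC(=O)c1c(CC=C(C)C)c(OC)cc2OC(C)(C)[C@@H](CO)c12)c1ccccc1
F6 | step 11 | [(3S)-4-ethenyl-6-methoxy-2,2-dimethyl-5-(3-methylbut-2-en-1-yl)-2,3-dihydro-1-benzofuran-3-yl]methanol | OC[C@H]1C(C)(C)Oc2cc(OC)c(CC=C(C)C)c(C=C)c21
F7 | step 11 | 4-bromo-1,2-bis[(tert-butyldimethylsilyl)oxy]benzene | Brc1ccc(O[Si](C)(C)C(C)(C)C)c(O[Si](C)(C)C(C)(C)C)c1
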